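**Retrosynthetic overview**

1. Numbering (germacrane type): ten-membered ring C1 (ketone) to C10 (methyl methine), C4 methyl carbinol, C6 ester carbon, lactone fused at C7/C8 (O8 to C12), C11=C13 methylene. The strategy rests on the C6–C7 bond: counted from the C1 ketone through C10, C9 and C8 it is the δ,ε bond, so with a C6=C7 alkene the carbocycle is an oxy-Cope product, atoms C1–C6 refold into a cyclohexanol, and C7=C8 and C9=C10 become its two alkenyl arms.
2. Endgame disconnections: C13 (Mannich methylenation), the C12 carbonyl (ether-to-lactone oxidation of a C8–O–C12 tetrahydrofuran), the isobutyrate, and C6–O/C7–H (hydroboration of C6=C7 on a C1/O4 bridged methyl ketal).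
3. Key disconnection: C8–C9, by anionic oxy-Cope ring expansion across C1–C6 of the trans-1-isopropenyl-2-(4,5-dihydrofuran-3-yl)cyclohexanol 15. O8 and C12 stay joined as a cyclic enol ether, which fixes the enol ether geometry and decides in advance that O8, not O6, closes the lactone.
4. 15 comes from (S)-linalool (source of C4) by ozonolysis, vinyl addition and ring-closing metathesis to enone 8, then α-iodination, Suzuki coupling with the commercial boronate 10, conjugate reduction and isopropenyl addition.
5. Ring order: cyclohexene (step 4; the five-membered ether ring is bought with 10), ten-membered carbocycle (step 10), C1–O–C4 bridge (step 11, opened in step 17), lactone carbonyl (step 14).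

Key step: step 10

Assumption: (S)-(+)-linalool of high enantiomeric purity is used; it supplies C4 unchanged, and every other stereocentre is set relative to it.
Assumption: the target is the open γ-hydroxy ketone as written; its C1/O4 hemiketal is taken as a ring-chain tautomer, not a separate product.
Remark: the numbering of line 1 is used for all ten-membered compounds; C7, C8, C11, C12 and O8 come from the dihydrofuran ring of 10.

**Route**

Step 1
Reactants: 1 (S)-(+)-linalool
Product: 2 (3S)-3,7-dimethyl-3-(triethylsilyloxy)octa-1,6-diene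
Conditions: Et3SiOTf, 2,6-lutidine, CH2Cl2, −78 to 0 °C
Reagents that add atoms: triethylsilyl trifluoromethanesulfonate, CC[Si](CC)(CC)OS(=O)(=O)C(F)(F)F
Why: O-silylation of a hindered tertiary alcohol with a silyl triflate and a hindered base is reliable and leaves the carbinol centre, the future C4, untouched.

Step 2
Reactants: 2 (3S)-3,7-dimethyl-3-(triethylsilyloxy)octa-1,6-diene
Product: 4 (4S)-4-methyl-4-(triethylsilyloxy)hex-5-enal, via secondary ozonide 3 (not isolated)
Conditions: O3, CH2Cl2, −78 °C (Sudan Red 7B end point); then PPh3, −78 °C to rt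
Reagents that add atoms: ozone, [O-][O+]=O
Why: Ozonolysis with reductive work-up cleaves the electron-rich trisubstituted alkene much faster than the vinyl group, which is deactivated and shielded by the neighbouring siloxy-bearing quaternary carbon, so the dye end point stops the reaction at the monoaldehyde.

Step 3
Reactants: 4 (4S)-4-methyl-4-(triethylsilyloxy)hex-5-enal; 5 vinylmagnesium bromide
Product: 6 (3RS,6S)-6-methyl-6-(triethylsilyloxy)octa-1,7-dien-3-ol
Conditions: CH2=CHMgBr, THF, −78 to 0 °C; then H2O
Reagents that add atoms: none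
Why: Grignard 1,2-addition to the unhindered aldehyde gives the allylic alcohol as both carbinol epimers, which does not matter because step 5 oxidises this centre.

Step 4
Reactants: 6 (3RS,6S)-6-methyl-6-(triethylsilyloxy)octa-1,7-dien-3-ol
Product: 7 (1RS,4S)-4-methyl-4-(triethylsilyloxy)cyclohex-2-en-1-ol
Conditions: second-generation Grubbs catalyst (H2IMes)(PCy3)Cl2Ru=CHPh (2 mol%), CH2Cl2, 40 °C
Reagents that add atoms: none
Why: Ring-closing metathesis of two monosubstituted alkenes closes the unstrained cyclohexene with loss of ethylene and tolerates the silyl ether and the free alcohol.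

Step 5
Reactants: 7 (1RS,4S)-4-methyl-4-(triethylsilyloxy)cyclohex-2-en-1-ol
Product: 8 (4S)-4-methyl-4-(triethylsilyloxy)cyclohex-2-en-1-one
Conditions: (n-Pr4N)RuO4 (5 mol%), N-methylmorpholine N-oxide, 4 Å MS, CH2Cl2, rt
Reagents that add atoms: none
Why: Ley–Griffith oxidation of the secondary allylic alcohol converges both carbinol epimers on one enone, in which the siloxy-bearing carbon is the only stereocentre (4S).

Step 6
Reactants: 8 (4S)-4-methyl-4-(triethylsilyloxy)cyclohex-2-en-1-one
Product: 9 (4S)-2-iodo-4-methyl-4-(triethylsilyloxy)cyclohex-2-en-1-one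
Conditions: I2, K2CO3, DMAP (20 mol%), THF–H2O (1:1), rt
Reagents that add atoms: iodine, [I][I]
Why: α-Iodination of the enone by conjugate addition of DMAP, iodination of the enolate and loss of DMAP (a Baylis–Hillman-type addition–elimination) is standard for 4,4-disubstituted cyclohexenones and does not touch the stereocentre.

Step 7
Reactants: 9 (4S)-2-iodo-4-methyl-4-(triethylsilyloxy)cyclohex-2-en-1-one; 10 2-(4,5-dihydrofuran-3-yl)-4,4,5,5-tetramethyl-1,3,2-dioxaborolane
Product: 11 (4S)-2-(4,5-dihydrofuran-3-yl)-4-methyl-4-(triethylsilyloxy)cyclohex-2-en-1-one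
Conditions: Pd(dppf)Cl2 (5 mol%), K3PO4, 1,4-dioxane–H2O (5:1), 60 °C
Reagents that add atoms: none
Why: Suzuki–Miyaura coupling of a 2-iodoenone with an alkenylboronate goes with retention at both partners, and the five-membered ring of 10 holds the enol ether oxygen trans to the new C6–C7 bond.

Step 8
Reactants: 11 (4S)-2-(4,5-dihydrofuran-3-yl)-4-methyl-4-(triethylsilyloxy)cyclohex-2-en-1-one
Product: 13 (2S,4S)-2-(4,5-dihydrofuran-3-yl)-4-methyl-4-(triethylsilyloxy)cyclohexan-1-one, via silyl enol ether 12 (not isolated)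
Conditions: [(Ph3P)CuH]6 (5 mol% Cu), PhMe2SiH, toluene, rt; then K2CO3 (20 mol%), MeOH, rt
Reagents that add atoms: none
Why: Copper hydride-catalysed 1,4-hydrosilylation (conjugate reduction) reduces only the enone alkene, and basic methanolysis of the silyl enol ether protonates C6 reversibly, so C6 settles under thermodynamic control with the dihydrofuranyl group equatorial and cis to the equatorial C4 methyl (siloxy group axial, as 4-oxygenated cyclohexanones prefer), the β,γ-unsaturated enol ether being favoured over the conjugated alkylidene isomer.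

Step 9
Reactants: 13 (2S,4S)-2-(4,5-dihydrofuran-3-yl)-4-methyl-4-(triethylsilyloxy)cyclohexan-1-one; 14 isopropenylmagnesium bromide
Product: 15 (1S,2S,4S)-2-(4,5-dihydrofuran-3-yl)-4-methyl-1-(prop-1-en-2-yl)-4-(triethylsilyloxy)cyclohexan-1-ol
Conditions: CeCl3 (anhydrous), CH2=C(CH3)MgBr, THF, −78 °C; then H2O
Reagents that add atoms: none
Why: Organocerium 1,2-addition suppresses enolisation of the α-alkenyl ketone, and equatorial attack anti to the neighbouring equatorial dihydrofuranyl group gives the axial alcohol with the two alkenyl groups trans (1S).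

Step 10
Reactants: 15 (1S,2S,4S)-2-(4,5-dihydrofuran-3-yl)-4-methyl-1-(prop-1-en-2-yl)-4-(triethylsilyloxy)cyclohexan-1-ol
Product: 19 (4S,8S,10R,6E)-8,12-epoxy-4-(triethylsilyloxy)-13-norgermacr-6-en-1-one, via potassium alkoxide 16 (not isolated), via potassium enolate 17 (not isolated), via C10-epimeric ketone 18 (not isolated)
Conditions: KH, 18-crown-6, THF, 0 °C to rt; then MeOH, rt, until the C10 ratio is constant; pH 7 buffer
Reagents that add atoms: none
Why: KH with 18-crown-6 gives the free alkoxide 16, which undergoes a concerted chair [3,3] shift (anionic oxy-Cope rearrangement, known for trans-1,2-dialkenylcyclohexanols giving (E)-cyclodec-5-enones) in which the C8–C9 bond forms while the C1–C6 bond is cleaved, and formation of enolate 17 makes it irreversible. The ten-membered ring arises by enlarging the six-membered ring by four atoms in the shift itself, so no cyclisation of an open chain and no high dilution are involved. C8 is set by the chair: with both alkenyl groups equatorial and trans, the ring bonds C1–C2 and C6–C5 are equatorial, the ring oxygen on C8 (held trans to C6 by the dihydrofuran ring) is equatorial too, and C9 therefore bonds to one face of C8 only (8S) and leaves the E C6=C7 alkene. C10 is set on protonation of the E enolate 17: the proton is expected to enter first from the open outer face and give 18 with the methyl turned over the ring, and methoxide formed in the quench equilibrates it through 17 to 19, in which the methyl lies on the periphery (10R). The step needs the chair [3,3] path to win over the boat path, the [1,3] shift and fragmentation of the alkoxide, which the trans-diequatorial alkenyl groups, the rigid cyclic enol ether and the unsubstituted C9 terminus secure.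

Step 11
Reactants: 19 (4S,8S,10R,6E)-8,12-epoxy-4-(triethylsilyloxy)-13-norgermacr-6-en-1-one
Product: 21 (1R,4S,8S,10R,6E)-1-methoxy-1,4:8,12-diepoxy-13-norgermacr-6-ene, via hydroxy ketone 20 (not isolated)
Conditions: camphorsulfonic acid (10 mol%), MeOH, HC(OMe)3, 0 °C to rt
Reagents that add atoms: methanol, CO
Why: Acid methanolysis of the tertiary silyl ether frees O4, which adds across the ring to the C1 ketone, and acid-catalysed exchange with methanol gives the five-membered bridged methyl ketal (transannular ketalisation), whose C1 configuration is forced by the cis bridge and which masks both the ketone and the tertiary alcohol.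

Step 12
Reactants: 21 (1R,4S,8S,10R,6E)-1-methoxy-1,4:8,12-diepoxy-13-norgermacr-6-ene
Product: 23 (1R,4S,6R,7R,8S,10R)-1-methoxy-1,4:8,12-diepoxy-13-norgermacran-6-ol, via C6 alkylborane 22 (not isolated)
Conditions: BH3·THF, THF, 0 °C to rt; then NaOH, H2O2, 0 °C
Reagents that add atoms: hydrogen peroxide, OO
Why: Hydroboration–oxidation puts boron on the less substituted C6 and adds H and B syn across the E alkene from the face that carries H8 (the other face is covered by the ring chain leaving C8 through C9, while O8 is held in the alkene plane by the tetrahydrofuran ring), so C7 (H cis to H8) and C6 (6R) are set together and the oxidation keeps the C6 configuration.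

Step 13
Reactants: 23 (1R,4S,6R,7R,8S,10R)-1-methoxy-1,4:8,12-diepoxy-13-norgermacran-6-ol; 24 isobutyric anhydride
Product: 25 (1R,4S,6R,7S,8S,10R)-1-methoxy-1,4:8,12-diepoxy-13-norgermacran-6-yl 2-methylpropanoate
Conditions: (i-PrCO)2O, Et3N, DMAP (10 mol%), CH2Cl2, rt
Reagents that add atoms: none
Why: DMAP-catalysed acylation esterifies the only free hydroxyl group, the secondary C6 alcohol, with retention (the C7 descriptor changes with the priorities only).

Step 14
Reactants: 25 (1R,4S,6R,7S,8S,10R)-1-methoxy-1,4:8,12-diepoxy-13-norgermacran-6-yl 2-methylpropanoate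
Product: 26 (1R,4S,6R,7S,8S,10R)-1-methoxy-1,4-epoxy-6-(2-methylpropanoyloxy)-13-norgermacran-12,8-olide
Conditions: RuCl3·xH2O (5 mol%), NaIO4, CCl4–MeCN–aq. phosphate buffer (pH 7), rt
Reagents that add atoms: sodium periodate, [Na+].[O-]I(=O)(=O)=O
Why: RuO4 formed in the flask oxidises a cyclic ether to the lactone at a methylene next to oxygen (ether-to-lactone oxidation), here the exposed C12 methylene in preference to the C8 methine at the ring fusion and to the electron-poor ketal methyl, while the buffer protects the ketal.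

Step 15
Reactants: 26 (1R,4S,6R,7S,8S,10R)-1-methoxy-1,4-epoxy-6-(2-methylpropanoyloxy)-13-norgermacran-12,8-olide; 27 dimethylmethylideneammonium iodide (Eschenmoser's salt)
Product: 29 (1R,4S,6R,7S,8S,10R,11RS)-13-(dimethylamino)-1-methoxy-1,4-epoxy-6-(2-methylpropanoyloxy)germacran-12,8-olide, via lithium lactone enolate 28 (not isolated)
Conditions: LiN(SiMe3)2, THF, −78 °C; then CH2=NMe2+ I−, −78 to 0 °C
Reagents that add atoms: none
Why: Kinetic enolisation takes the lactone methylene, which is both more acidic and more accessible than the isobutyrate methine, and the enolate is aminomethylated by the iminium salt (Mannich reaction), the C11 centre formed here disappearing in step 16.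

Step 16
Reactants: 29 (1R,4S,6R,7S,8S,10R,11RS)-13-(dimethylamino)-1-methoxy-1,4-epoxy-6-(2-methylpropanoyloxy)germacran-12,8-olide
Product: 31 (1R,4S,6R,7S,8S,10R)-1-methoxy-1,4-epoxy-6-(2-methylpropanoyloxy)germacr-11(13)-en-12,8-olide, via trimethylammonium iodide 30 (not isolated)
Conditions: MeI, MeOH, rt; then aq. NaHCO3, CH2Cl2, rt
Reagents that add atoms: none
Why: Quaternisation of the amine and base-induced β-elimination of trimethylamine (Hofmann-type elimination through the lactone enolate) give the exocyclic C11=C13 methylene without touching the ester or the ketal.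

Step 17
Reactants: 31 (1R,4S,6R,7S,8S,10R)-1-methoxy-1,4-epoxy-6-(2-methylpropanoyloxy)germacr-11(13)-en-12,8-olide
Product: 33 (4S,6R,7S,8S,10R)-4-hydroxy-6-(2-methylpropanoyloxy)-1-oxogermacr-11(13)-en-12,8-olide (CNP0293926.1), via C1 hemiketal 32 (not isolated)
Conditions: pyridinium p-toluenesulfonate (20 mol%), acetone–H2O (10:1), 40 °C
Reagents that add atoms: water, O
Why: Mild acid hydrolysis of the mixed ketal gives the hemiketal, which opens to the γ-hydroxy ketone and so frees the C1 ketone and the C4 alcohol in one operation, under conditions too mild to enolise C10 or to harm the ester and the α-methylene lactone.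

**Compound list**

1 | (S)-(+)-linalool, (3S)-3,7-dimethylocta-1,6-dien-3-ol | C=C[C@@](C)(O)CCC=C(C)C | starting material
2 | (3S)-3,7-dimethyl-3-(triethylsilyloxy)octa-1,6-diene | C=C[C@@](C)(O[Si](CC)(CC)CC)CCC=C(C)C | intermediate
3 | secondary ozonide of 2 (1,2,4-trioxolane at the former C6=C7 bond) | CC1(C)OOC(CC[C@](C)(O[Si](CC)(CC)CC)C=C)O1 | intermediate
4 | (4S)-4-methyl-4-(triethylsilyloxy)hex-5-enal | O=CCC[C@](C)(O[Si](CC)(CC)CC)C=C | intermediate
5 | vinylmagnesium bromide | C=C[Mg]Br | starting material
6 | (3RS,6S)-6-methyl-6-(triethylsilyloxy)octa-1,7-dien-3-ol | C=CC(O)CC[C@](C)(O[Si](CC)(CC)CC)C=C | intermediate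
7 | (1RS,4S)-4-methyl-4-(triethylsilyloxy)cyclohex-2-en-1-ol | OC1C=C[C@@](C)(O[Si](CC)(CC)CC)CC1 | intermediate
8 | (4S)-4-methyl-4-(triethylsilyloxy)cyclohex-2-en-1-one | O=C1C=C[C@@](C)(O[Si](CC)(CC)CC)CC1 | intermediate
9 | (4S)-2-iodo-4-methyl-4-(triethylsilyloxy)cyclohex-2-en-1-one | O=C1C(I)=C[C@@](C)(O[Si](CC)(CC)CC)CC1 | intermediate
10 | 2-(4,5-dihydrofuran-3-yl)-4,4,5,5-tetramethyl-1,3,2-dioxaborolane | CC1(C)OB(OC1(C)C)C2=COCC2 | starting material
11 | (4S)-2-(4,5-dihydrofuran-3-yl)-4-methyl-4-(triethylsilyloxy)cyclohex-2-en-1-one | O=C1C(C2=COCC2)=C[C@@](C)(O[Si](CC)(CC)CC)CC1 | intermediate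
12 | (4S)-2-(4,5-dihydrofuran-3-yl)-1-(dimethylphenylsilyloxy)-4-methyl-4-(triethylsilyloxy)cyclohex-1-ene | C[Si](C)(c1ccccc1)OC2=C(C3=COCC3)C[C@@](C)(O[Si](CC)(CC)CC)CC2 | intermediate
13 | (2S,4S)-2-(4,5-dihydrofuran-3-yl)-4-methyl-4-(triethylsilyloxy)cyclohexan-1-one | O=C1CC[C@](C)(O[Si](CC)(CC)CC)C[C@H]1C2=COCC2 | intermediate
14 | isopropenylmagnesium bromide | C=C(C)[Mg]Br | starting material
15 | (1S,2S,4S)-2-(4,5-dihydrofuran-3-yl)-4-methyl-1-(prop-1-en-2-yl)-4-(triethylsilyloxy)cyclohexan-1-ol (key-step precursor) | C=C(C)[C@]1(O)CC[C@](C)(O[Si](CC)(CC)CC)C[C@H]1C2=COCC2 | intermediate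
16 | potassium alkoxide of 15 | C=C(C)[C@]1([O-])CC[C@](C)(O[Si](CC)(CC)CC)C[C@H]1C2=COCC2.[K+] | intermediate
17 | potassium C1(10)-enolate of 19 (O cis to C9, E C6=C7) | O1[C@H]2C/C(C)=C(\[O-])CC[C@](C)(O[Si](CC)(CC)CC)C/C=C2\CC1.[K+] | intermediate
18 | (4S,8S,10S,6E)-8,12-epoxy-4-(triethylsilyloxy)-13-norgermacr-6-en-1-one (C10 epimer of 19) | O1[C@H]2C[C@H](C)C(=O)CC[C@](C)(O[Si](CC)(CC)CC)C/C=C2\CC1 | intermediate
19 | (4S,8S,10R,6E)-8,12-epoxy-4-(triethylsilyloxy)-13-norgermacr-6-en-1-one (key-step product: ten-membered ketone, E C6=C7, C8–O–C12 tetrahydrofuran) | O1[C@H]2C[C@@H](C)C(=O)CC[C@](C)(O[Si](CC)(CC)CC)C/C=C2\CC1 | intermediate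
20 | (4S,8S,10R,6E)-8,12-epoxy-4-hydroxy-13-norgermacr-6-en-1-one | O1[C@H]2C[C@@H](C)C(=O)CC[C@](C)(O)C/C=C2\CC1 | intermediate
21 | (1R,4S,8S,10R,6E)-1-methoxy-1,4:8,12-diepoxy-13-norgermacr-6-ene | CO[C@]12CC[C@](C)(O1)C/C=C3\CCO[C@H]3C[C@H]2C | intermediate
22 | C6 alkylborane from 21 (BH2 on C6, H on C7, configuration as in 23) | CO[C@]12CC[C@](C)(O1)C[C@@H]([BH2])[C@H]3CCO[C@H]3C[C@H]2C | intermediate
23 | (1R,4S,6R,7R,8S,10R)-1-methoxy-1,4:8,12-diepoxy-13-norgermacran-6-ol | CO[C@]12CC[C@](C)(O1)C[C@@H](O)[C@H]3CCO[C@H]3C[C@H]2C | intermediate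
24 | isobutyric anhydride | CC(C)C(=O)OC(=O)C(C)C | starting material
25 | (1R,4S,6R,7S,8S,10R)-1-methoxy-1,4:8,12-diepoxy-13-norgermacran-6-yl 2-methylpropanoate | CO[C@]12CC[C@](C)(O1)C[C@@H](OC(=O)C(C)C)[C@H]3CCO[C@H]3C[C@H]2C | intermediate
26 | (1R,4S,6R,7S,8S,10R)-1-methoxy-1,4-epoxy-6-(2-methylpropanoyloxy)-13-norgermacran-12,8-olide | CO[C@]12CC[C@](C)(O1)C[C@@H](OC(=O)C(C)C)[C@H]3CC(=O)O[C@H]3C[C@H]2C | intermediate
27 | dimethylmethylideneammonium iodide (Eschenmoser's salt) | C=[N+](C)C.[I-] | starting material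
28 | lithium enolate of lactone 26 | CO[C@]12CC[C@](C)(O1)C[C@@H](OC(=O)C(C)C)[C@H]3C=C([O-])O[C@H]3C[C@H]2C.[Li+] | intermediate
29 | (1R,4S,6R,7S,8S,10R,11RS)-13-(dimethylamino)-1-methoxy-1,4-epoxy-6-(2-methylpropanoyloxy)germacran-12,8-olide | CO[C@]12CC[C@](C)(O1)C[C@@H](OC(=O)C(C)C)[C@H]3C(CN(C)C)C(=O)O[C@H]3C[C@H]2C | intermediate
30 | trimethylammonium iodide from 29 | CO[C@]12CC[C@](C)(O1)C[C@@H](OC(=O)C(C)C)[C@H]3C(C[N+](C)(C)C)C(=O)O[C@H]3C[C@H]2C.[I-] | intermediate
31 | (1R,4S,6R,7S,8S,10R)-1-methoxy-1,4-epoxy-6-(2-methylpropanoyloxy)germacr-11(13)-en-12,8-olide | CO[C@]12CC[C@](C)(O1)C[C@@H](OC(=O)C(C)C)[C@H]3C(=C)C(=O)O[C@H]3C[C@H]2C | intermediate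
32 | (1R,4S,6R,7S,8S,10R)-1-hydroxy-1,4-epoxy-6-(2-methylpropanoyloxy)germacr-11(13)-en-12,8-olide (hemiketal) | O[C@]12CC[C@](C)(O1)C[C@@H](OC(=O)C(C)C)[C@H]3C(=C)C(=O)O[C@H]3C[C@H]2C | intermediate
33 | (4S,6R,7S,8S,10R)-4-hydroxy-6-(2-methylpropanoyloxy)-1-oxogermacr-11(13)-en-12,8-olide (CNP0293926.1) | C=C1C(=O)O[C@H]2C[C@@H](C)C(=O)CC[C@](C)(O)C[C@@H](OC(=O)C(C)C)[C@@H]12 | target

**Step count**

Total step count: 17.
Longest linear sequence: 17 steps, from 1 to 33 (10 is bought).

**Steps most likely to fail**

Step 10. The equilibration at C10 may not come to rest on the side of the 10R ketone, or the methyl-bearing terminus may slow the shift enough for fragmentation of the alkoxide to compete. The fallback sets out from 13 and comes back at 19. Ketone 13 is treated with vinylmagnesium bromide 5 and CeCl3 to give the vinyl carbinol F1. KH and 18-crown-6 convert it through its potassium alkoxide F2, by the same chair shift, into the C10-unsubstituted potassium enolate F3. Iodomethane added at −78 °C then alkylates F3 from the open outer face, which sets C10 kinetically as 10R and gives 19 (tandem oxy-Cope rearrangement and enolate alkylation).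

Step 11. The acid may trigger bond formation across the ring between the activated C1 carbon and the C6=C7 alkene, or enolise C10 through an enol ether. The fallback sets out from 19 and comes back at 21 without any acid. n-Bu4NF buffered with AcOH removes the silyl group, and the hydroxy ketone 20 closes to the C1 hemiketal F4. Ag2O and iodomethane (Purdie methylation) then O-methylate F4 to 21.

Step 14. The oxidation may attack the C8 methine or over-oxidise, or the ketal may hydrolyse in the periodate medium. The fallback sets out from 25 and comes back at 26, replacing the direct metal-oxo oxidation by a radical hydroxylation followed by an alcohol oxidation. Photoexcited (n-Bu4N)4W10O32 (365 nm, O2, MeCN) abstracts a hydrogen atom from the exposed C12 methylene and gives the C12 hydroperoxide F5. PPh3 reduces it to the lactol F6, and TEMPO (cat.) with PhI(OAc)2 oxidises F6 to 26.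

Further compounds
F1 | step 10 | (1R,2S,4S)-2-(4,5-dihydrofuran-3-yl)-1-ethenyl-4-methyl-4-(triethylsilyloxy)cyclohexan-1-ol | C=C[C@]1(O)CC[C@](C)(O[Si](CC)(CC)CC)C[C@H]1C2=COCC2
F2 | step 10 | potassium alkoxide of F1 | C=C[C@]1([O-])CC[C@](C)(O[Si](CC)(CC)CC)C[C@H]1C2=COCC2.[K+]
F3 | step 10 | potassium C1(10)-enolate of the 10-demethyl analogue of 19 | O1[C@H]2C/C=C(\[O-])CC[C@](C)(O[Si](CC)(CC)CC)C/C=C2\CC1.[K+]
F4 | step 11 | (1R,4S,8S,10R,6E)-1,4:8,12-diepoxy-13-norgermacr-6-en-1-ol (hemiketal) | O[C@]12CC[C@](C)(O1)C/C=C3\CCO[C@H]3C[C@H]2C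
F5 | step 14 | 12-hydroperoxide of 25 (both C12 epimers) | CO[C@]12CC[C@](C)(O1)C[C@@H](OC(=O)C(C)C)[C@H]3CC(OO)O[C@H]3C[C@H]2C
F6 | step 14 | 12-hydroxy derivative of 25 (lactol, both C12 epimers) | CO[C@]12CC[C@](C)(O1)C[C@@H](OC(=O)C(C)C)[C@H]3CC(O)O[C@H]3C[C@H]2C
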